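## Retrosynthetic overview

1. Endgame: esterify the only free hydroxyl (C8–OH), then one fluoride step frees the acid and three hydroxyls; the hydroxy acid never meets acid, so the 6,12-lactone is avoided.
2. The only ring (cyclohexane C5–C10) is closed at C7–C8 by a SmI2 ketyl-radical 6-exo cyclization of a C8 aldehyde onto a 2-(acetoxymethyl)enoate; loss of acetate gives the C7 acrylate, and the chair sets C7 and C8.
3. C5–C6: catalytic asymmetric chromium allylation of enal fragment 2 with allyl bromide fragment 1 (anti; sets C5 and C6).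
4. C10: Evans dienolate alkylation of an N-tigloyl oxazolidinone with ethylene sulfate gives (S)-α-methyl-α-vinylbutyrolactone, which a 2-lithioallyl silyl ether opens (brings C3, C4, C15).
5. Fragment 2 (C6, C7, C11–C13): Morita–Baylis–Hillman adduct of dimethoxyacetaldehyde and an acrylate, acetate transposition, acetal hydrolysis.

Assumption: elemane locants are used (ring C5–C10; C10 carries CH3-14 and vinyl C1=C2; C5 carries C4(=C3H2)C15H2OH; C7 carries C11(=C13H2)C12OOH), and the auxiliary and TADDOL enantiomers named are those the usual facial models predict, to be exchanged for the mirror image if a sense proves opposite.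

## Route

Step 1
Reactants: 1 (E)-2-methylbut-2-enoyl chloride (tigloyl chloride)
Product: 2 (R)-4-benzyl-3-[(E)-2-methylbut-2-enoyl]oxazolidin-2-one
Conditions: (R)-4-benzyloxazolidin-2-one, n-BuLi, THF, −78 °C; then 1, −78 → 0 °C
Reagents that add atoms: (R)-4-benzyloxazolidin-2-one, O=C1N[C@H](Cc2ccccc2)CO1
Why: N-acylation of the lithiated Evans auxiliary installs the chiral controller; no stereocentre is formed.

Step 2
Reactants: 2 (R)-4-benzyl-3-[(E)-2-methylbut-2-enoyl]oxazolidin-2-one; 3 1,3,2-dioxathiolane 2,2-dioxide (ethylene sulfate)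
Product: 6 (S)-3-methyl-3-vinyldihydrofuran-2(3H)-one, via alkyl sulfate salt 4 (not isolated), via hydroxy imide 5 (not isolated)
Conditions: NaN(SiMe3)2, THF, −78 °C; 3, −78 → −20 °C; then 20% aq. H2SO4, THF, 25 → 50 °C
Reagents that add atoms: none
Why: Evans-type deconjugative α-alkylation of the chelated sodium dienolate (methyl syn to O, electrophile anti to benzyl) sets the C10 quaternary centre as S, the cyclic sulfate acting as a hydroxyethyl cation equivalent whose acid hydrolysis triggers lactonization and releases the auxiliary.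

Step 3
Reactants: 7 2-bromoprop-2-en-1-ol
Product: 8 (2-bromoallyloxy)(tert-butyl)dimethylsilane
Conditions: t-BuMe2SiCl, imidazole, CH2Cl2, 0 °C → rt
Reagents that add atoms: tert-butyldimethylsilyl chloride, CC(C)(C)[Si](C)(C)Cl
Why: routine silylation of the primary allylic alcohol; no stereocentre.

Step 4
Reactants: 8 (2-bromoallyloxy)(tert-butyl)dimethylsilane; 6 (S)-3-methyl-3-vinyldihydrofuran-2(3H)-one
Product: 11 (S)-2-[(tert-butyldimethylsilyloxy)methyl]-4-methyl-6-(triethylsilyloxy)-4-vinylhex-1-en-3-one, via vinyllithium 9 (not isolated), via lithium alkoxide 10 (not isolated)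
Conditions: 8, t-BuLi (2.0 equiv per 8), Et2O, −78 °C; then 6, −78 °C; then Et3SiCl, −78 → 0 °C
Reagents that add atoms: chlorotriethylsilane, CC[Si](CC)(CC)Cl
Why: bromine–lithium exchange gives the 2-lithioallyl ether, which adds once to the hindered α-quaternary lactone, and O-silylation of the ring-opened alkoxide traps the ω-silyloxy enone; C10 is untouched.

Step 5
Reactants: 11 (S)-2-[(tert-butyldimethylsilyloxy)methyl]-4-methyl-6-(triethylsilyloxy)-4-vinylhex-1-en-3-one
Product: 12 (4S)-2-[(tert-butyldimethylsilyloxy)methyl]-4-methyl-6-(triethylsilyloxy)-4-vinylhex-1-en-3-ol (both C3 epimers)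
Conditions: i-Bu2AlH, CH2Cl2, −78 °C
Reagents that add atoms: none
Why: 1,2-reduction of the α-methylene ketone; the new carbinol centre is irrelevant because it becomes sp2 in step 6.

Step 6
Reactants: 12 (4S)-2-[(tert-butyldimethylsilyloxy)methyl]-4-methyl-6-(triethylsilyloxy)-4-vinylhex-1-en-3-ol
Product: 13 (S)-1-bromo-2-[(tert-butyldimethylsilyloxy)methyl]-4-methyl-6-(triethylsilyloxy)-4-vinylhex-2-ene (E/Z mixture; fragment 1)
Conditions: CBr4, PPh3, 2,6-lutidine, CH2Cl2, −20 → 0 °C
Reagents that add atoms: carbon tetrabromide, BrC(Br)(Br)Br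
Why: Appel bromination, in which direct substitution at the neopentyl carbinol is blocked so bromide enters with allylic transposition (SN2′); alkene geometry is immaterial because the derived allylchromium equilibrates.

Step 7
Reactants: 14 acryloyl chloride
Product: 15 2-(trimethylsilyl)ethyl acrylate
Conditions: Me3SiCH2CH2OH, Et3N, CH2Cl2, 0 °C
Reagents that add atoms: 2-(trimethylsilyl)ethanol, C[Si](C)(C)CCO
Why: simple acylation that installs a fluoride-labile ester for the future C12 acid.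

Step 8
Reactants: 15 2-(trimethylsilyl)ethyl acrylate; 16 2,2-dimethoxyacetaldehyde
Product: 17 2-(trimethylsilyl)ethyl 2-(1-hydroxy-2,2-dimethoxyethyl)acrylate (racemic)
Conditions: DABCO (0.5 equiv), 1,4-dioxane/H2O (1:1), rt, 48 h
Reagents that add atoms: none
Why: Morita–Baylis–Hillman reaction of an activated α-alkoxy aldehyde; the racemic carbinol centre is erased in step 9.

Step 9
Reactants: 17 2-(trimethylsilyl)ethyl 2-(1-hydroxy-2,2-dimethoxyethyl)acrylate
Product: 19 2-(trimethylsilyl)ethyl (E)-2-(acetoxymethyl)-4,4-dimethoxybut-2-enoate, via secondary acetate 18 (not isolated)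
Conditions: Ac2O, Et3N, DMAP (cat.), CH2Cl2, 0 °C; then DABCO (1.0 equiv), THF, 60 °C
Reagents that add atoms: acetic anhydride, CC(=O)OC(C)=O
Why: acetylation followed by DABCO-mediated SN2′–SN2′ transposition of the Morita–Baylis–Hillman acetate gives the thermodynamic (E)-2-(acetoxymethyl)enoate.

Step 10
Reactants: 19 2-(trimethylsilyl)ethyl (E)-2-(acetoxymethyl)-4,4-dimethoxybut-2-enoate
Product: 20 2-(trimethylsilyl)ethyl (E)-2-(acetoxymethyl)-4-oxobut-2-enoate (fragment 2)
Conditions: Amberlyst-15, acetone/H2O (20:1), rt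
Reagents that add atoms: water, O
Why: mild acid hydrolysis of the dimethyl acetal; the E geometry keeps the aldehyde away from the ester, so no pseudo-acid lactol forms.

Step 11
Reactants: 13 (S)-1-bromo-2-[(tert-butyldimethylsilyloxy)methyl]-4-methyl-6-(triethylsilyloxy)-4-vinylhex-2-ene; 20 2-(trimethylsilyl)ethyl (E)-2-(acetoxymethyl)-4-oxobut-2-enoate
Product: 21 2-(trimethylsilyl)ethyl (2E,4S,5R,6S)-2-(acetoxymethyl)-5-[3-(tert-butyldimethylsilyloxy)prop-1-en-2-yl]-6-methyl-4,8-bis(triethylsilyloxy)-6-vinyloct-2-enoate (elemane locants 5R,6S,10S)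
Conditions: CrCl2 (10 mol%), the enantiomer of C2-symmetric 3,6-di-tert-butyl-1,8-bis(4-isopropyl-4,5-dihydrooxazol-2-yl)-9H-carbazole (12 mol%) that gives 21, Mn powder (2 equiv), i-Pr2NEt (0.3 equiv), Et3SiCl (1.5 equiv), THF, 0 °C → rt
Reagents that add atoms: chlorotriethylsilane, CC[Si](CC)(CC)Cl
Why: catalytic asymmetric Nozaki–Hiyama–Kishi allylation in which the equilibrating γ-substituted allylchromium adds through C5 in a chair transition state (anti C5/C6) to the ligand-selected Re face of the aldehyde, while the chlorosilane turns over chromium and delivers the C6 silyl ether directly.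

Step 12
Reactants: 21 the bis(triethylsilyl) ether from step 11
Product: 22 2-(trimethylsilyl)ethyl (2E,4S,5R,6S)-2-(acetoxymethyl)-5-[3-(tert-butyldimethylsilyloxy)prop-1-en-2-yl]-6-methyl-8-oxo-4-(triethylsilyloxy)-6-vinyloct-2-enoate
Conditions: (COCl)2, DMSO, CH2Cl2, −78 → −40 °C; then Et3N, −78 → 0 °C
Reagents that add atoms: none
Why: Swern conditions oxidatively cleave the primary triethylsilyl ether straight to the aldehyde while the hindered secondary triethylsilyl and the tert-butyldimethylsilyl ethers survive; no stereocentre is touched.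

Step 13
Reactants: 22 the C8 aldehyde from step 12
Product: 23 2-(trimethylsilyl)ethyl 8α-hydroxy-6α-(triethylsilyloxy)-15-(tert-butyldimethylsilyloxy)elema-1,3,11(13)-trien-12-oate (5R,6R,7R,8S,10S; C5 and C7 side chains β-equatorial, O6 and O8 α-equatorial, C10 methyl β-axial)
Conditions: SmI2 (2.5 equiv), HMPA (6 equiv), THF, −78 °C, 30 min; sat. aq. NH4Cl at −78 °C
Reagents that add atoms: none
Why: SmI2 ketyl–olefin radical cyclization, in which the C8 ketyl radical adds 6-exo-trig to C7 of the enoate through a chair with the C5, C6, C7 and C8 substituents equatorial (C10 methyl axial) and the resulting trivalent samarium enolate expels acetate to unveil the acrylate, so the ring, C7 and C8 (trans-diequatorial) are set in one step.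

Step 14
Reactants: 24 2-(hydroxymethyl)acrylic acid
Product: 26 2-[(tert-butyldimethylsilyloxy)methyl]acrylic acid, via silyl ester 25 (not isolated)
Conditions: t-BuMe2SiCl (2.2 equiv), imidazole, DMF, rt; then K2CO3 (cat.), MeOH/H2O, rt; aqueous citric acid to pH 4
Reagents that add atoms: tert-butyldimethylsilyl chloride, CC(C)(C)[Si](C)(C)Cl
Why: bis-silylation followed by selective hydrolysis of the labile silyl ester leaves the silyl ether acid; no stereocentre.

Step 15
Reactants: 23 the C8 alcohol from step 13; 26 2-[(tert-butyldimethylsilyloxy)methyl]acrylic acid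
Product: 27 2-(trimethylsilyl)ethyl 8α-{2-[(tert-butyldimethylsilyloxy)methyl]acryloyloxy}-6α-(triethylsilyloxy)-15-(tert-butyldimethylsilyloxy)elema-1,3,11(13)-trien-12-oate
Conditions: EDC·HCl, DMAP (cat.), CH2Cl2, 0 °C → rt
Reagents that add atoms: none
Why: Steglich esterification of the only free hydroxyl (equatorial C8–OH), with retention at C8.

Step 16
Reactants: 27 the fully protected ester from step 15
Product: 28 8α-[2-(hydroxymethyl)acryloyloxy]-6α,15-dihydroxyelema-1,3,11(13)-trien-12-oic acid (5R,6R,7S,8S,10S; target CNP0509685.1)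
Conditions: tris(dimethylamino)sulfonium difluorotrimethylsilicate (6 equiv), DMF, 0 °C → rt; aq. NH4Cl work-up at 0 °C
Reagents that add atoms: none
Why: fluoride-mediated global deprotection removes both tert-butyldimethylsilyl ethers, the triethylsilyl ether and the 2-(trimethylsilyl)ethyl ester (β-elimination to ethylene) without acid, so the 6-hydroxy acid does not lactonize and no stereocentre is touched.

## Compound list

1 | (E)-2-methylbut-2-enoyl chloride (tigloyl chloride) | C/C=C(\C)C(Cl)=O | starting material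
2 | (R)-4-benzyl-3-[(E)-2-methylbut-2-enoyl]oxazolidin-2-one | C/C=C(\C)C(=O)N1[C@H](Cc2ccccc2)COC1=O | intermediate
3 | 1,3,2-dioxathiolane 2,2-dioxide (ethylene sulfate) | O=S1(=O)OCCO1 | starting material
4 | sodium (S)-3-[(R)-4-benzyl-2-oxooxazolidine-3-carbonyl]-3-methylpent-4-enyl sulfate | [Na+].[O-]S(=O)(=O)OCC[C@@](C)(C=C)C(=O)N1[C@H](Cc2ccccc2)COC1=O | intermediate (not isolated)
5 | (R)-4-benzyl-3-[(S)-2-(2-hydroxyethyl)-2-methylbut-3-enoyl]oxazolidin-2-one | OCC[C@@](C)(C=C)C(=O)N1[C@H](Cc2ccccc2)COC1=O | intermediate (not isolated)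
6 | (S)-3-methyl-3-vinyldihydrofuran-2(3H)-one | C=C[C@]1(C)CCOC1=O | intermediate
7 | 2-bromoprop-2-en-1-ol | C=C(Br)CO | starting material
8 | (2-bromoallyloxy)(tert-butyl)dimethylsilane | C=C(Br)CO[Si](C)(C)C(C)(C)C | intermediate
9 | [3-(tert-butyldimethylsilyloxy)prop-1-en-2-yl]lithium | [Li]C(=C)CO[Si](C)(C)C(C)(C)C | intermediate (not isolated)
10 | lithium (S)-5-[(tert-butyldimethylsilyloxy)methyl]-3-methyl-4-oxo-3-vinylhex-5-en-1-olate | [Li+].[O-]CC[C@@](C)(C=C)C(=O)C(=C)CO[Si](C)(C)C(C)(C)C | intermediate (not isolated)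
11 | (S)-2-[(tert-butyldimethylsilyloxy)methyl]-4-methyl-6-(triethylsilyloxy)-4-vinylhex-1-en-3-one | CC[Si](CC)(CC)OCC[C@@](C)(C=C)C(=O)C(=C)CO[Si](C)(C)C(C)(C)C | intermediate
12 | (4S)-2-[(tert-butyldimethylsilyloxy)methyl]-4-methyl-6-(triethylsilyloxy)-4-vinylhex-1-en-3-ol (C3 epimers) | CC[Si](CC)(CC)OCC[C@@](C)(C=C)C(O)C(=C)CO[Si](C)(C)C(C)(C)C | intermediate
13 | (S)-1-bromo-2-[(tert-butyldimethylsilyloxy)methyl]-4-methyl-6-(triethylsilyloxy)-4-vinylhex-2-ene (E/Z mixture) | CC[Si](CC)(CC)OCC[C@@](C)(C=C)C=C(CBr)CO[Si](C)(C)C(C)(C)C | intermediate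
14 | acryloyl chloride | C=CC(Cl)=O | starting material
15 | 2-(trimethylsilyl)ethyl acrylate | C=CC(=O)OCC[Si](C)(C)C | intermediate
16 | 2,2-dimethoxyacetaldehyde | COC(OC)C=O | starting material
17 | 2-(trimethylsilyl)ethyl 2-(1-hydroxy-2,2-dimethoxyethyl)acrylate (racemic) | C=C(C(O)C(OC)OC)C(=O)OCC[Si](C)(C)C | intermediate
18 | 2-(trimethylsilyl)ethyl 2-(1-acetoxy-2,2-dimethoxyethyl)acrylate (racemic) | C=C(C(OC(C)=O)C(OC)OC)C(=O)OCC[Si](C)(C)C | intermediate (not isolated)
19 | 2-(trimethylsilyl)ethyl (E)-2-(acetoxymethyl)-4,4-dimethoxybut-2-enoate | COC(OC)/C=C(\COC(C)=O)C(=O)OCC[Si](C)(C)C | intermediate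
20 | 2-(trimethylsilyl)ethyl (E)-2-(acetoxymethyl)-4-oxobut-2-enoate | O=C/C=C(\COC(C)=O)C(=O)OCC[Si](C)(C)C | intermediate
21 | 2-(trimethylsilyl)ethyl (2E,4S,5R,6S)-2-(acetoxymethyl)-5-[3-(tert-butyldimethylsilyloxy)prop-1-en-2-yl]-6-methyl-4,8-bis(triethylsilyloxy)-6-vinyloct-2-enoate | CC[Si](CC)(CC)OCC[C@@](C)(C=C)[C@H](C(=C)CO[Si](C)(C)C(C)(C)C)[C@@H](O[Si](CC)(CC)CC)/C=C(\COC(C)=O)C(=O)OCC[Si](C)(C)C | intermediate
22 | 2-(trimethylsilyl)ethyl (2E,4S,5R,6S)-2-(acetoxymethyl)-5-[3-(tert-butyldimethylsilyloxy)prop-1-en-2-yl]-6-methyl-8-oxo-4-(triethylsilyloxy)-6-vinyloct-2-enoate | O=CC[C@@](C)(C=C)[C@H](C(=C)CO[Si](C)(C)C(C)(C)C)[C@@H](O[Si](CC)(CC)CC)/C=C(\COC(C)=O)C(=O)OCC[Si](C)(C)C | intermediate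
23 | 2-(trimethylsilyl)ethyl 8α-hydroxy-6α-(triethylsilyloxy)-15-(tert-butyldimethylsilyloxy)elema-1,3,11(13)-trien-12-oate (5R,6R,7R,8S,10S) | C=C[C@]1(C)C[C@H](O)[C@@H](C(=C)C(=O)OCC[Si](C)(C)C)[C@H](O[Si](CC)(CC)CC)[C@H]1C(=C)CO[Si](C)(C)C(C)(C)C | intermediate
24 | 2-(hydroxymethyl)acrylic acid | C=C(CO)C(=O)O | starting material
25 | tert-butyldimethylsilyl 2-[(tert-butyldimethylsilyloxy)methyl]acrylate | C=C(CO[Si](C)(C)C(C)(C)C)C(=O)O[Si](C)(C)C(C)(C)C | intermediate (not isolated)
26 | 2-[(tert-butyldimethylsilyloxy)methyl]acrylic acid | C=C(CO[Si](C)(C)C(C)(C)C)C(=O)O | intermediate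
27 | 2-(trimethylsilyl)ethyl 8α-{2-[(tert-butyldimethylsilyloxy)methyl]acryloyloxy}-6α-(triethylsilyloxy)-15-(tert-butyldimethylsilyloxy)elema-1,3,11(13)-trien-12-oate (5R,6R,7R,8S,10S) | C=C[C@]1(C)C[C@H](OC(=O)C(=C)CO[Si](C)(C)C(C)(C)C)[C@@H](C(=C)C(=O)OCC[Si](C)(C)C)[C@H](O[Si](CC)(CC)CC)[C@H]1C(=C)CO[Si](C)(C)C(C)(C)C | intermediate
28 | 8α-[2-(hydroxymethyl)acryloyloxy]-6α,15-dihydroxyelema-1,3,11(13)-trien-12-oic acid (5R,6R,7S,8S,10S) | C=C[C@]1(C)C[C@H](OC(=O)C(=C)CO)[C@@H](C(=C)C(=O)O)[C@H](O)[C@H]1C(=C)CO | target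

## Step count and risks

Total step count: 16. Longest linear sequence: 10 steps (1, 2, 4, 5, 6, 11, 12, 13, 15, 16).

Three steps most likely to fail:

- **Step 2.** A hindered sodium dienolate must open a cyclic sulfate to build a quaternary centre, and both rate and facial sense are untested for this pairing. Fallback, from 2 back to 6: the same dienolate is alkylated with tert-butyl bromoacetate to give the imide tert-butyl ester F1. Trifluoroacetic acid in CH2Cl2 gives the imide acid F2. Isobutyl chloroformate and N-methylmorpholine give the mixed anhydride F3, which NaBH4 at −15 °C reduces chemoselectively to hydroxy imide 5. On mild acid work-up 5 lactonizes to 6 and releases the auxiliary.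

- **Step 11.** The new bond forms at a neopentyl γ-carbon, and the catalyst must override any bias from C10 on a functionalized enal. Fallback, from 13 back to 21: magnesium turnings in THF convert 13 into the allylmagnesium bromide F4. Transmetalation at −78 °C with chloro(cyclopentadienyl)[(4S,5S)-2,2-dimethyl-α,α,α′,α′-tetraphenyl-1,3-dioxolane-4,5-dimethanolato]titanium (tetravalent titanium) gives the equilibrating chiral allyltitanium complex F5. F5 adds to enal 20 at −78 °C under reagent control (anti, Re face) to give, after aqueous NH4F work-up, the free C6 alcohol F6. Et3SiCl and imidazole in DMF convert F6 into 21.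

- **Step 13.** Pinacol coupling or simple aldehyde reduction may compete, and the samarium alkoxide may lactonize onto the new ester. Fallback, from 22 back to 23, with no new compound (F0): Pd(PPh3)4 (zerovalent palladium, 5 mol%) ionizes the allylic acetate, and InI (monovalent indium, 1.5 equiv) in THF at rt reduces the π-allyl complex to an allylindium. This adds through C7 to the C8 aldehyde in the same chair arrangement (umpolung allylation) and gives 23 directly.

## Further compounds

F1 | step 2 | (R)-4-benzyl-3-[(S)-2-(2-tert-butoxy-2-oxoethyl)-2-methylbut-3-enoyl]oxazolidin-2-one | CC(C)(C)OC(=O)C[C@@](C)(C=C)C(=O)N1[C@H](Cc2ccccc2)COC1=O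
F2 | step 2 | (S)-3-[(R)-4-benzyl-2-oxooxazolidine-3-carbonyl]-3-methylpent-4-enoic acid | OC(=O)C[C@@](C)(C=C)C(=O)N1[C@H](Cc2ccccc2)COC1=O
F3 | step 2 | isobutyl carbonic anhydride of F2 | CC(C)COC(=O)OC(=O)C[C@@](C)(C=C)C(=O)N1[C@H](Cc2ccccc2)COC1=O
F4 | step 11 | allylmagnesium bromide derived from 13 | CC[Si](CC)(CC)OCC[C@@](C)(C=C)C=C(C[Mg]Br)CO[Si](C)(C)C(C)(C)C
F5 | step 11 | (cyclopentadienyl)[(4S,5S)-TADDOLato]titanium allyl derived from F4 | CC1(C)O[C@@H]([C@H](O1)C(O2)(c1ccccc1)c1ccccc1)C(O[Ti]2(C3C=CC=C3)CC(CO[Si](C)(C)C(C)(C)C)=C[C@](C)(C=C)CCO[Si](CC)(CC)CC)(c1ccccc1)c1ccccc1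
F6 | step 11 | 2-(trimethylsilyl)ethyl (2E,4S,5R,6S)-2-(acetoxymethyl)-5-[3-(tert-butyldimethylsilyloxy)prop-1-en-2-yl]-4-hydroxy-6-methyl-8-(triethylsilyloxy)-6-vinyloct-2-enoate | CC[Si](CC)(CC)OCC[C@@](C)(C=C)[C@H](C(=C)CO[Si](C)(C)C(C)(C)C)[C@@H](O)/C=C(\COC(C)=O)C(=O)OCC[Si](C)(C)C
F0 | step 13 | none | none
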